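**Retrosynthetic overview**
1. Macrocarpal N comes from a 2,6-dimethoxyphenyl diketone by late work on the arene: para C–H hydroxylation, double formylation, O-demethylation.
2. The α-cyclopropyl ketone comes from a 1,2-shift of a cis-cyclopropyl group from the carbonyl carbon to the CHCl carbon of a 2-chlorocyclopentanone. The cyclopropyl Grignard reagent comes from 3,3-dimethylcyclopropene and a masked 3-oxobutyl Grignard reagent by asymmetric carbomagnesiation.
3. Key step: the 2-chlorocyclopentanone comes from a 2,2-disubstituted cyclobutanone and LiCHCl2 by a one-carbon ring expansion in which the quaternary carbon migrates with retention.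
4. The cyclobutanone carrying the quaternary/benzylic pair comes from an (E)-arylidenecyclobutanone, iBuMgBr and MeI. The arylidene ketone comes from cyclobutanone and 2,6-dimethoxybenzaldehyde, itself made from 1,3-dimethoxybenzene.
5. Ring order: the arene and the four-membered ring are bought, the four-membered ring is expanded to the five-membered ring, and the cyclopropane is built in a side branch and joined last.

Assumption: the sense of induction of the two chiral copper catalysts (steps 3 and 8) is taken by analogy with the closest known substrates. If a first run shows the opposite sense, the mirror-image ligand is used and nothing else changes.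

**Step 1**
Reactants: 1 1,3-dimethoxybenzene
Product: 3 2,6-dimethoxybenzaldehyde, via 2,6-dimethoxyphenyllithium 2 (not isolated)
Conditions: n-BuLi, THF, 0 to 23 °C; DMF, 0 °C; 1 M HCl
Reagents that add atoms: N,N-dimethylformamide CN(C)C=O
Why: Directed ortho-metalation, in which both methoxy groups steer n-BuLi to C-2, followed by standard formylation of the aryllithium with DMF; no stereocentre is formed.

**Step 2**
Reactants: 3 2,6-dimethoxybenzaldehyde; 4 cyclobutanone
Product: 8 (2E)-2-[(2,6-dimethoxyphenyl)methylidene]cyclobutan-1-one, via lithium cyclobutenolate 5 (not isolated), via lithium aldolate 6 (not isolated), via aldol mesylate 7 (not isolated)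
Conditions: 4, LiN(iPr)2, THF, -78 °C; 3; MsCl, -78 to 0 °C; DBU, 23 °C
Reagents that add atoms: none
Why: Directed aldol addition followed by mesylate elimination (a stepwise aldol condensation) avoids the double condensation seen with hydroxide, and the (E)-alkene forms because the twisted aryl group stays away from the carbonyl group.

**Step 3**
Reactants: 8 (2E)-2-[(2,6-dimethoxyphenyl)methylidene]cyclobutan-1-one; 9 isobutylmagnesium bromide
Product: 11 (2R)-2-[(1R)-1-(2,6-dimethoxyphenyl)-3-methylbutyl]-2-methylcyclobutan-1-one, via bromomagnesium enolate 10 (not isolated)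
Conditions: 9 (1.05 equiv, slow addition), CuBr·SMe2 (5 mol%), (R)-1-[(Sp)-2-(diphenylphosphino)ferrocenyl]ethyldicyclohexylphosphine (6 mol%), tBuOMe, -78 °C; MeI, DMPU, -78 to 0 °C
Reagents that add atoms: iodomethane CI
Why: Copper-catalysed asymmetric conjugate addition of a Grignard reagent to an s-cis enone sets the benzylic centre under ligand control, and the ring-locked enolate 10 is then methylated anti to the aryl group in its A(1,3)-minimised conformer (benzylic H eclipsing the C–OMg side), which sets the quaternary centre in the required relative sense (tandem conjugate addition–enolate alkylation).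

**Step 4 (key ring expansion)**
Reactants: 11 (2R)-2-[(1R)-1-(2,6-dimethoxyphenyl)-3-methylbutyl]-2-methylcyclobutan-1-one
Product: 15 (3R)-2-chloro-3-[(1R)-1-(2,6-dimethoxyphenyl)-3-methylbutyl]-3-methylcyclopentan-1-one as both C-2 epimers, via lithium dichloromethyl carbinolate 12 (not isolated), via dilithiated carbenoid 13 (not isolated), via lithium chloroenolate 14 (not isolated)
Conditions: CH2Cl2, LiN(iPr)2, THF, -100 °C; 11; LiN(iPr)2 (2 equiv), -78 to -20 °C; AcOH, -78 °C
Reagents that add atoms: dichloromethane ClCCl
Why: β-Oxido carbenoid (semipinacol-type) one-carbon ring expansion, in which strain release drives the 1,2-shift and the more substituted (quaternary) ring carbon migrates to the carbenoid carbon with retention, so both existing stereocentres are kept and the new CHCl carbon ends up between C=O and the quaternary carbon.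

**Step 5**
Reactants: 16 2-methylpropene
Product: 17 1,1-dibromo-2,2-dimethylcyclopropane
Conditions: CHBr3, KOtBu, pentane, -20 to 23 °C
Reagents that add atoms: bromoform BrC(Br)Br
Why: Dibromocarbene addition to an electron-rich 1,1-disubstituted alkene is a standard gem-dihalocyclopropanation; no stereocentre is formed.

**Step 6**
Reactants: 17 1,1-dibromo-2,2-dimethylcyclopropane
Product: 18 1-bromo-2,2-dimethylcyclopropane (racemic)
Conditions: EtMgBr (1.2 equiv), Ti(OiPr)4 (2 mol%), Et2O, 23 °C
Reagents that add atoms: none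
Why: Titanium-catalysed hydrodebromination of gem-dibromocyclopropanes with EtMgBr stops cleanly at the monobromide, and the new stereocentre is erased in the next step.

**Step 7**
Reactants: 18 1-bromo-2,2-dimethylcyclopropane
Product: 19 3,3-dimethylcyclopropene
Conditions: KOtBu, DMSO, 23 °C; N2 sweep into toluene at -78 °C
Reagents that add atoms: none
Why: 1,2-Dehydrobromination (E2) with KOtBu/DMSO is the standard route to 3,3-disubstituted cyclopropenes, and the volatile product is carried out of the base as it forms.

**Step 8**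
Reactants: 15 (3R)-2-chloro-3-[(1R)-1-(2,6-dimethoxyphenyl)-3-methylbutyl]-3-methylcyclopentan-1-one; 19 3,3-dimethylcyclopropene; 20 2-(2-bromoethyl)-2-methyl-1,3-dioxolane
Product: 25 (2R,3R)-2-{(1R,3R)-2,2-dimethyl-3-[2-(2-methyl-1,3-dioxolan-2-yl)ethyl]cyclopropyl}-3-[(1S)-1-(2,6-dimethoxyphenyl)-3-methylbutyl]-3-methylcyclopentan-1-one, via ketal Grignard reagent 21 (not isolated), via cis-cyclopropylmagnesium bromide 22 (not isolated), via bromomagnesium chlorohydrinate 23 (not isolated), via ketone epimer mixture 24 (not isolated)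
Conditions: 20, Mg, THF, 30 °C; 19, CuBr·SMe2 (5 mol%), (R)-DTBM-SEGPHOS (6 mol%), toluene–Et2O, -30 °C; 15, LaCl3·2LiCl (30 mol%), -78 to 0 °C; toluene, 70 °C; K2CO3, MeOH, 23 °C
Reagents that add atoms: none
Why: Proposed new method: a one-flask asymmetric carbomagnesiation / carbonyl addition / chlorohydrinate semipinacol sequence in which a fully substituted, configurationally defined cyclopropyl group is the migrating group; ligand-controlled syn-carbometalation of 19 sets both cyclopropane centres and gives the cis, configurationally stable Grignard reagent 22, which adds to either epimer of 15 anti to the C–Cl dipole, so that in 23 the cyclopropyl–C bond is antiperiplanar to C–Cl while the cis O–Mg group cannot close an epoxide; on heating, alkoxide push and magnesium-assisted loss of chloride drive the 1,2-shift with retention at the migrating cyclopropyl carbon (the only other aligned shift is a ring contraction that would cost a cyclobutane), and base equilibration of the enolisable α-centre then places the cyclopropyl group trans to the bulky 1-arylalkyl group; the closest known reaction types are the addition of aryl Grignard reagents to 2-chlorocycloalkanones with thermal rearrangement of the magnesium chlorohydrinate to 2-arylcycloalkanones, and the trapping of cyclopropylmagnesium species from copper-catalysed carbomagnesiation of cyclopropenes by simple electrophiles.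

**Step 9**
Reactants: 25 (the ketal ketone from step 8)
Product: 28 (2R,3R)-2-[(1R,3R)-2,2-dimethyl-3-(3-oxobutyl)cyclopropyl]-3-[(1S)-1-(4-hydroxy-2,6-dimethoxyphenyl)-3-methylbutyl]-3-methylcyclopentan-1-one, via aryl pinacol boronate 26 (not isolated), via ketal phenol 27 (not isolated)
Conditions: [Ir(OMe)(cod)]2 (2 mol%), dtbpy (4 mol%), B2pin2, THF, 80 °C; H2O2, NaOH, 0 °C; 1 M HCl, THF, 23 °C
Reagents that add atoms: hydrogen peroxide OO; water O
Why: Sterically governed iridium-catalysed aromatic C–H borylation takes the only ring C–H without an ortho substituent (para to the alkyl group), boronate oxidation then gives the phenol while the base-sensitive 1,7-diketone is still masked, and the acid finish hydrolyses the dioxolane without touching any stereocentre.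

**Step 10**
Reactants: 28 (the phenol diketone from step 9)
Product: 29 2-hydroxy-4,6-dimethoxy-5-{(1S)-1-[(1R,2R)-2-[(1R,3R)-2,2-dimethyl-3-(3-oxobutyl)cyclopropyl]-1-methyl-3-oxocyclopentyl]-3-methylbutyl}benzene-1,3-dicarbaldehyde
Conditions: Cl2CHOMe (6 equiv), TiCl4 (8 equiv), CH2Cl2, -78 to 0 °C; 1 M HCl
Reagents that add atoms: dichloromethyl methyl ether COC(Cl)Cl; water O
Why: Double Rieche formylation, in which the titanium phenoxide directs the electrophile to the two positions ortho to OH; these are the only free ring positions and stay activated by three oxygen donors after the first formylation.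

**Step 11**
Reactants: 29 (the dimethyl ether dialdehyde from step 10)
Product: 30 macrocarpal N
Conditions: BCl3 (8 equiv), CH2Cl2, -78 to 0 °C; H2O
Reagents that add atoms: none
Why: Chelation-assisted aryl methyl ether cleavage works because each OMe lies ortho to a formyl group, so BCl3 binds C=O and OMe together and chloride removes the methyl group at or below 0 °C, conditions that the ketones, the unactivated cyclopropane and all five stereocentres tolerate.

**Compound list**
1 | 1,3-dimethoxybenzene | COc1cccc(OC)c1 | starting material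
2 | 2,6-dimethoxyphenyllithium | [Li]c1c(OC)cccc1OC | intermediate
3 | 2,6-dimethoxybenzaldehyde | COc1cccc(OC)c1C=O | intermediate
4 | cyclobutanone | O=C1CCC1 | starting material
5 | lithium cyclobut-1-en-1-olate | [Li]OC1=CCC1 | intermediate
6 | lithium (2,6-dimethoxyphenyl)(2-oxocyclobutyl)methanolate (racemic, syn/anti mixture) | [Li]OC(c1c(OC)cccc1OC)C1CCC1=O | intermediate
7 | (2,6-dimethoxyphenyl)(2-oxocyclobutyl)methyl methanesulfonate (racemic, syn/anti mixture) | CS(=O)(=O)OC(c1c(OC)cccc1OC)C1CCC1=O | intermediate
8 | (2E)-2-[(2,6-dimethoxyphenyl)methylidene]cyclobutan-1-one | O=C1CC/C1=C\c1c(OC)cccc1OC | intermediate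
9 | isobutylmagnesium bromide | CC(C)C[Mg]Br | starting material
10 | bromomagnesium 2-[(1S)-1-(2,6-dimethoxyphenyl)-3-methylbutyl]cyclobut-1-en-1-olate | Br[Mg]OC1=C(CC1)[C@H](CC(C)C)c1c(OC)cccc1OC | intermediate
11 | (2R)-2-[(1R)-1-(2,6-dimethoxyphenyl)-3-methylbutyl]-2-methylcyclobutan-1-one (benzylic centre spatially as in 10; the descriptor changes only through CIP ranking) | O=C1CC[C@]1(C)[C@H](CC(C)C)c1c(OC)cccc1OC | intermediate
12 | lithium 1-(dichloromethyl)cyclobutan-1-olate derived from 11 (carbinol centre undefined, other centres as in 11) | [Li]OC1(C(Cl)Cl)CC[C@]1(C)[C@H](CC(C)C)c1c(OC)cccc1OC | intermediate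
13 | C-lithiated form of 12 (β-oxido dichlorocarbenoid) | [Li]OC1(C([Li])(Cl)Cl)CC[C@]1(C)[C@H](CC(C)C)c1c(OC)cccc1OC | intermediate
14 | lithium 2-chlorocyclopent-1-en-1-olate bearing the 3-methyl and 3-(1-aryl-3-methylbutyl) groups (centres as in 11) | [Li]OC1=C(Cl)[C@](C)(CC1)[C@H](CC(C)C)c1c(OC)cccc1OC | intermediate
15 | (3R)-2-chloro-3-[(1R)-1-(2,6-dimethoxyphenyl)-3-methylbutyl]-3-methylcyclopentan-1-one (both C-2 epimers) | ClC1C(=O)CC[C@]1(C)[C@H](CC(C)C)c1c(OC)cccc1OC | intermediate
16 | 2-methylpropene | CC(C)=C | starting material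
17 | 1,1-dibromo-2,2-dimethylcyclopropane | CC1(C)CC1(Br)Br | intermediate
18 | 1-bromo-2,2-dimethylcyclopropane (racemic) | CC1(C)CC1Br | intermediate
19 | 3,3-dimethylcyclopropene | CC1(C)C=C1 | intermediate
20 | 2-(2-bromoethyl)-2-methyl-1,3-dioxolane | CC1(CCBr)OCCO1 | starting material
21 | [2-(2-methyl-1,3-dioxolan-2-yl)ethyl]magnesium bromide | CC1(CC[Mg]Br)OCCO1 | intermediate
22 | {(1S,3S)-2,2-dimethyl-3-[2-(2-methyl-1,3-dioxolan-2-yl)ethyl]cyclopropyl}magnesium bromide (Mg and side chain cis) | CC1(CC[C@@H]2[C@H]([Mg]Br)C2(C)C)OCCO1 | intermediate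
23 | bromomagnesium alkoxide of the chlorohydrin from 15 and 22 (cyclopropyl on C-1 trans to Cl on C-2, both C-2 series; other centres as in 15 and 22) | CC1(CC[C@@H]2[C@H](C3(O[Mg]Br)CC[C@](C)([C@H](CC(C)C)c4c(OC)cccc4OC)C3Cl)C2(C)C)OCCO1 | intermediate
24 | 25 as a mixture with its C-2 epimer | CC1(CC[C@@H]2[C@H](C3C(=O)CC[C@]3(C)[C@H](CC(C)C)c3c(OC)cccc3OC)C2(C)C)OCCO1 | intermediate
25 | (2R,3R)-2-{(1R,3R)-2,2-dimethyl-3-[2-(2-methyl-1,3-dioxolan-2-yl)ethyl]cyclopropyl}-3-[(1S)-1-(2,6-dimethoxyphenyl)-3-methylbutyl]-3-methylcyclopentan-1-one (cyclopropane cis; cyclopropyl trans to the arylalkyl group) | CC1(CC[C@@H]2[C@H]([C@H]3C(=O)CC[C@]3(C)[C@H](CC(C)C)c3c(OC)cccc3OC)C2(C)C)OCCO1 | intermediate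
26 | 4-(pinacolatoboryl) derivative of 25 (boron para to the alkyl group) | CC1(CC[C@@H]2[C@H]([C@H]3C(=O)CC[C@]3(C)[C@H](CC(C)C)c3c(OC)cc(B4OC(C)(C)C(C)(C)O4)cc3OC)C2(C)C)OCCO1 | intermediate
27 | 4-hydroxy derivative of 25 (ketal still in place) | CC1(CC[C@@H]2[C@H]([C@H]3C(=O)CC[C@]3(C)[C@H](CC(C)C)c3c(OC)cc(O)cc3OC)C2(C)C)OCCO1 | intermediate
28 | (2R,3R)-2-[(1R,3R)-2,2-dimethyl-3-(3-oxobutyl)cyclopropyl]-3-[(1S)-1-(4-hydroxy-2,6-dimethoxyphenyl)-3-methylbutyl]-3-methylcyclopentan-1-one | CC(=O)CC[C@@H]1[C@H]([C@H]2C(=O)CC[C@]2(C)[C@H](CC(C)C)c2c(OC)cc(O)cc2OC)C1(C)C | intermediate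
29 | 2-hydroxy-4,6-dimethoxy-5-{(1S)-1-[(1R,2R)-2-[(1R,3R)-2,2-dimethyl-3-(3-oxobutyl)cyclopropyl]-1-methyl-3-oxocyclopentyl]-3-methylbutyl}benzene-1,3-dicarbaldehyde | CC(=O)CC[C@@H]1[C@H]([C@H]2C(=O)CC[C@]2(C)[C@H](CC(C)C)c2c(OC)c(C=O)c(O)c(C=O)c2OC)C1(C)C | intermediate
30 | macrocarpal N, 2,4,6-trihydroxy-5-{(1S)-1-[(1R,2R)-2-[(1R,3R)-2,2-dimethyl-3-(3-oxobutyl)cyclopropyl]-1-methyl-3-oxocyclopentyl]-3-methylbutyl}benzene-1,3-dicarbaldehyde | CC(=O)CC[C@@H]1[C@H]([C@H]2C(=O)CC[C@]2(C)[C@H](CC(C)C)c2c(O)c(C=O)c(O)c(C=O)c2O)C1(C)C | target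

**Totals**
Total step count: 11.
Longest linear sequence: 8 steps (1, 2, 3, 4, 8, 9, 10, 11). The cyclopropene branch (5, 6, 7) joins at step 8.

**The three steps most likely to fail**

Step 8 (the proposed new step). There are four risks.
- The hindered Grignard reagent 22 may enolise or reduce 15 instead of adding to it.
- Addition syn to chlorine would give an epoxide and then the regioisomeric ketone.
- The shift onto a carbon next to the quaternary centre may be slow.
- A Favorskii-type pathway may compete.

The fallback uses known chemistry: addition of a selenium-stabilised carbanion to a cyclobutanone, then ring enlargement of the β-hydroxyselenide with migration of the more substituted carbon. It sets out from 11 and 22 and does not need 15. Compound 22 is quenched with DMF to give cis-(1S,3R)-2,2-dimethyl-3-[2-(2-methyl-1,3-dioxolan-2-yl)ethyl]cyclopropanecarbaldehyde F7. MeSeH with ZnCl2 at 0 °C converts the aldehyde, which reacts much faster than the dioxolane, into the bis(methylseleno)acetal F8. n-BuLi at -78 °C cleaves one C–Se bond to give the α-selenoalkyllithium F9, which adds to the strained ketone 11 to give the β-hydroxyselenide F10. MeOTf methylates selenium to give the selenonium triflate F11, and K2CO3 then triggers loss of Me2Se with migration of the quaternary ring carbon. This gives 24, where the fallback rejoins the route (K2CO3/MeOH to 25).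

Step 3. The strained carbonyl group may undergo 1,2-addition, and the di-ortho-substituted aryl group may erode rate and enantioselectivity. The fallback replaces catalyst control by resolution through union with the enantiopure cyclopropane. It sets out from 8. Stoichiometric iBu2CuLi (from iBuLi and CuI) in Et2O at -78 °C, followed by MeI/DMPU, is a standard cuprate addition–alkylation with the same A(1,3) control. It gives 11 together with its mirror image, (2S)-2-[(1S)-1-(2,6-dimethoxyphenyl)-3-methylbutyl]-2-methylcyclobutan-1-one F1. Steps 4 and 8 are run on this racemate. F1 gives the mirror-image chloroketone F2, and because 22 is a single enantiomer, F2 ends as the (2S,3S,1'R) diastereomer of the coupled ketone F3. F3 is removed by chromatography, and the fallback rejoins the route at 25.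

Step 4. The carbinolate 12 may close to a chloro-oxirane and end as an α-chloro aldehyde, or the second deprotonation may be incomplete. The fallback separates ring expansion from chlorination and makes the carbenoid by halogen–lithium exchange. It sets out from 11. LiCHBr2 (from CH2Br2 and LiN(iPr)2) adds to 11, and after an aqueous quench the dibromomethyl carbinol F4 is isolated. n-BuLi (2.2 equiv) at -95 °C deprotonates the OH group, exchanges one bromine, and on warming gives the ring-expanded, regiodefined lithium enolate F5. TMSCl traps this as the trimethylsilyl enol ether F6, and N-chlorosuccinimide in CH2Cl2 at 0 °C chlorinates it at the carbon next to the quaternary centre. The fallback rejoins the route at 15.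

**Further compounds**
F1 | step 3 | (2S)-2-[(1S)-1-(2,6-dimethoxyphenyl)-3-methylbutyl]-2-methylcyclobutan-1-one (enantiomer of 11) | O=C1CC[C@@]1(C)[C@@H](CC(C)C)c1c(OC)cccc1OC
F2 | step 3 | (3S)-2-chloro-3-[(1S)-1-(2,6-dimethoxyphenyl)-3-methylbutyl]-3-methylcyclopentan-1-one (enantiomeric series of 15) | ClC1C(=O)CC[C@@]1(C)[C@@H](CC(C)C)c1c(OC)cccc1OC
F3 | step 3 | (2S,3S)-2-{(1R,3R)-2,2-dimethyl-3-[2-(2-methyl-1,3-dioxolan-2-yl)ethyl]cyclopropyl}-3-[(1R)-1-(2,6-dimethoxyphenyl)-3-methylbutyl]-3-methylcyclopentan-1-one (diastereomer of 25) | CC1(CC[C@@H]2[C@H]([C@@H]3C(=O)CC[C@@]3(C)[C@@H](CC(C)C)c3c(OC)cccc3OC)C2(C)C)OCCO1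
F4 | step 4 | 1-(dibromomethyl)cyclobutan-1-ol derived from 11 (carbinol centre undefined) | OC1(C(Br)Br)CC[C@]1(C)[C@H](CC(C)C)c1c(OC)cccc1OC
F5 | step 4 | lithium cyclopent-1-en-1-olate bearing the 3-methyl and 3-(1-aryl-3-methylbutyl) groups | [Li]OC1=C[C@](C)(CC1)[C@H](CC(C)C)c1c(OC)cccc1OC
F6 | step 4 | trimethylsilyl enol ether of F5 | C[Si](C)(C)OC1=C[C@](C)(CC1)[C@H](CC(C)C)c1c(OC)cccc1OC
F7 | step 8 | cis-(1S,3R)-2,2-dimethyl-3-[2-(2-methyl-1,3-dioxolan-2-yl)ethyl]cyclopropanecarbaldehyde | CC1(CC[C@@H]2[C@H](C=O)C2(C)C)OCCO1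
F8 | step 8 | bis(methylseleno)acetal of F7 | CC1(CC[C@@H]2[C@H](C([Se]C)[Se]C)C2(C)C)OCCO1
F9 | step 8 | α-(methylseleno)cyclopropylmethyllithium from F8 | CC1(CC[C@@H]2[C@H](C([Li])[Se]C)C2(C)C)OCCO1
F10 | step 8 | β-hydroxyselenide from F9 and 11 (two new centres undefined) | CC1(CC[C@@H]2[C@H](C([Se]C)C3(O)CC[C@]3(C)[C@H](CC(C)C)c3c(OC)cccc3OC)C2(C)C)OCCO1
F11 | step 8 | dimethylselenonium triflate of F10 | CC1(CC[C@@H]2[C@H](C([Se+](C)C)C3(O)CC[C@]3(C)[C@H](CC(C)C)c3c(OC)cccc3OC)C2(C)C)OCCO1.[O-]S(=O)(=O)C(F)(F)F
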